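**Assumption:** geraniol of high E purity (free of nerol) is used, because the Z isomer would lead to the diastereomeric side-chain diol.

## Analysis of the target

Target 28 is a flavone. Ring A carries hydroxyls at C5 and C7 and a prenyl group at C6, ring B is a 2',4'-dihydroxyphenyl group on C2, and C3 carries a 2,3-dihydroxy-3,7-dimethyloct-6-enyl chain, which is a geranyl unit hydrated across its inner double bond. The only stereocentres are the neighbouring carbinol carbons of that chain, C2'' (secondary, S) and C3'' (tertiary, R). Their relationship is that of anti addition of two oxygens across an E-trisubstituted alkene, so both can come from one epoxide of geraniol opened with a single inversion. The molecule is sensitive: two trisubstituted alkenes sit close to nucleophilic hydroxyls (C5-OH and C7-OH next to the prenyl group, the tertiary C3''-OH near the chain terminus), so strong acid leads to chromans and cyclic ethers. Hydrogenolysis and electrophilic oxidants are excluded, and the four phenols are electron-rich. The real difficulty is regiochemical. C6 and C8 of ring A differ only in which of the two oxygens ortho to the C4 carbonyl (O1 on C8a, or the oxygen on C5) is part of ring C, so any route that lets both oxygens compete gives 6-prenyl and 8-prenyl flavones together. The strategy rests on ring A: C8a (bearing O1) and C4a (bearing the C4 carbonyl) are adjacent carbons flanked by the C5 oxygen. These are exactly the two atoms a carboxylic acid delivers to an aryne. The 5,7-dioxy-6-prenyl array also comes from a mirror-symmetric phenol, so only one aryne is possible.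

## Retrosynthetic reasoning

**Protecting groups.** Target 28 is traced back to flavone 27, in which the four phenols are methoxymethyl ethers and the diol is an acetonide. All five groups fall under one mild acid treatment, and all survive organolithium reagents, fluoride and amide bases. The forward step only has to be gentle enough to spare the two alkenes.

**Ring C.** In 27 the O1–C2 bond is cut first (cyclodehydration of diketone 26), then the C2–C3 bond (intramolecular acyl transfer in aryl ester 25), and finally the ester bond, which leads to ketone 24 and acid 22. Cutting here and not elsewhere fixes without ambiguity that ring B sits on C2 and the chain on C3, since the chain is already the alkyl part of the ketone and ring B arrives as the acyl donor. The forward sequence requires that 24 has exactly one free hydroxyl ortho to the ketone, on the future C8a, and a protected oxygen on the future C5. Ring closure must also happen before any protecting group is lost. Acid 22 is used directly with a carbodiimide rather than as its acid chloride, so that no hydrogen chloride is formed next to the acetal ethers.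

**Key disconnection.** Ketone 24 is cut at two bonds at once, O–C8a and C4–C4a, which gives aryne precursor 10 and carboxylic acid 19. This is the only disconnection that installs the free C8a hydroxyl and the acyl group in one step and in a defined orientation; a Friedel–Crafts or Fries approach would have to choose between two equivalent-looking ortho positions after the fact. What is gained is full convergence: the whole stereodefined chain arrives as a simple acid, and ring A arrives with its oxygen pattern already differentiated. The forward reaction has to generate aryne 23, add the carboxylate oxygen to the carbon remote from the flanking ether, and transfer the acyl group to the neighbouring carbon.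

**Aryne precursor.** Triflate 10 goes back to bromophenol 7 by silylation, bromine–lithium exchange with oxygen-to-carbon silyl shift, and triflation, and 7 goes back to symmetric phenol 6 by ring bromination. Because 6 has a mirror plane through C1 and C4, bromination at either ortho carbon gives the same compound, so no regiochemical question arises. Phenol 6 is cut at the aryl–prenyl bond to silyl ether 3 and bromide 4: the position between the two acetal ethers of 3 is the most acidic ring position, and the bulky silyl ether neither directs nor migrates. Ether 3 comes from bis-ether 2, which comes from triol 1.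

**Chain acid.** Acid 19 goes back through ester 18 to lactone 17, and through lactone ester 16 to the bond between C2 and C3 of the acid. That bond is made by opening terminal epoxide 15 with a two-carbon nucleophile at its unsubstituted carbon, a reaction that cannot touch either stereocentre. Epoxide 15 comes from tosylate 14 and triol 13. Triol 13 is cut to epoxy alcohol 12 by acid-catalysed hydrolysis with inversion at the tertiary carbon, and 12 comes from alcohol 11 by asymmetric epoxidation. Placing the stereochemical steps at the very start, on the allylic alcohol, also solves the chemoselectivity problem between the two trisubstituted alkenes, since only the allylic one is epoxidised.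

**Ring B.** Acid 22 comes from acid 20 by exhaustive acetal protection and selective cleavage of the ester-type acetal via 21.

## Alternatives that were turned down

**Alternative 1:** biomimetic Claisen closure of ring A on a pyranone.
- Disconnection: the C4a–C5 bond of ring A, made last on a preformed 4-pyranone that already carries ring B and the chain.
- Forward key step: Mg(OMe)2 converts pyranone β-ketoester A2 into a chelated polyenolate. The pyranone carbon that becomes C4a attacks the methyl ester, ring A closes, and tautomerisation gives flavone A1 with a free 5,7-diol.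
- For: the prenyl position is fixed by the connectivity of the open chain, so the two ring A oxygens never have to be told apart and need no protection. On this point it is stronger than the chosen route.
- Against: A2 is a long linear target in itself, a 2,3,6-trisubstituted pyranone built with the stereodefined chain in place and then extended by a prenylated malonyl unit. Its most acidic site is the carbon between ketone and ester, and that enolate deactivates the very ester that must be attacked. O-acylation of the enolised side-chain ketone competes with attack from carbon.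
- Comparison: the chosen route gives up the protecting-group-free ring A but joins two independently made fragments late, in a reaction whose regiochemistry is controlled by a substituent in the substrate.

**Alternative 2:** de novo construction of ring B by alkyne benzannulation.
- Disconnection: bonds C1'–C2' and C5'–C6' of ring B.
- Forward key step: 2-ethynylchromone A4 reacts with bis-silyloxy diene A5. The cycloadduct loses methanol and the silyl groups and gives flavone A3 with a free resorcinol ring.
- For: the positions of the ring B hydroxyls follow from the polarity of A5, and ring B needs no protection.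
- Against: ring B is the simplest part of the molecule and is available from 20 in one step. A4 still needs the whole of ring A with its regiochemical problem, ring C, and extra steps for the ethynyl group. A4 is also a doubly activated acceptor, and A5 may add at C2 of the chromone instead of the alkyne terminus.
- Comparison: the route is clearly longer than the chosen one and leaves the hard part of the target unsolved. The chosen strategy spends its key step on ring A, where the difficulty lies.

**Alternative 3:** formyl C–H annulation of a salicylaldehyde with an aryl alkyl alkyne.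
- Disconnection: bonds C3–C4 and O1–C2 of ring C.
- Forward key step: with [Cp*RhCl2]2 and Cu(OAc)2 the formyl C–H bond of salicylaldehyde A7 adds across alkyne A8, and C–O bond formation closes ring C to give protected flavone A6, which is identical with 27.
- For: it is the most step-economical of all. A7 would come in one step from phenol 6 by ortho-formylation, A8 from epoxide 15 by alkynylation and ketalisation, and ring C forms in one operation where the chosen route needs three. On step count it is stronger.
- Against: nothing in the substrates enforces the orientation of alkyne insertion. An aryl group with an ortho acetal ether is twisted out of conjugation, which weakens the usual preference for aryl next to oxygen, and the wrong orientation gives a 2-alkyl-3-aryl chromone. The aldehyde is flanked by two oxygens, which slows acyl–metal formation and favours decarbonylation. A stoichiometric divalent copper oxidant at high temperature acts on an electron-rich arene with two allylic systems.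
- Comparison: the chosen route is longer but every selectivity is fixed by structure. The aryne step is governed by the flanking ether, and the assignment of C2 and C3 by which partner is the ketone. No transition metal or oxidant meets the prenyl groups.

Key step: step 15

## Route

Step 1
Reactants: 1 phloroglucinol (benzene-1,3,5-triol)
Product: 2 3,5-bis(methoxymethoxy)phenol
Conditions: MeOCH2Cl (2.0 equiv), i-Pr2NEt (2.2 equiv), DMF, 0 °C to rt; chromatographic separation from mono- and tris-ether
Reagents that add atoms: chloromethyl methyl ether, COCCl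
Why: O-alkylation of a phenol with an α-chloro ether; the three hydroxyls are equivalent, so two equivalents should give the bis-ether as the main component of a statistical mixture, from which it is separated and the mono-ether resubmitted.

Step 2
Reactants: 2 3,5-bis(methoxymethoxy)phenol
Product: 3 [3,5-bis(methoxymethoxy)phenoxy]tri(propan-2-yl)silane
Conditions: i-Pr3SiCl, imidazole, DMF, rt
Reagents that add atoms: chlorotri(propan-2-yl)silane, CC(C)[Si](Cl)(C(C)C)C(C)C
Why: Standard silylation of the only free hydroxyl; the bulky silyl ether tolerates butyllithium, does not direct metalation and shields its own ortho positions.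

Step 3
Reactants: 3 [3,5-bis(methoxymethoxy)phenoxy]tri(propan-2-yl)silane; 4 1-bromo-3-methylbut-2-ene
Product: 5 [3,5-bis(methoxymethoxy)-4-(3-methylbut-2-en-1-yl)phenoxy]tri(propan-2-yl)silane
Conditions: n-BuLi, TMEDA, THF, 0 °C; CuI (10 mol%), then 4, −30 °C to rt
Reagents that add atoms: none
Why: Directed ortho-metalation at the ring carbon between the two chelating methoxymethoxy groups, the most acidic site, followed by copper-catalysed allylic substitution at the primary carbon of 4; the symmetry of 3 makes the product a single compound.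

Step 4
Reactants: 5 [3,5-bis(methoxymethoxy)-4-(3-methylbut-2-en-1-yl)phenoxy]tri(propan-2-yl)silane
Product: 6 3,5-bis(methoxymethoxy)-4-(3-methylbut-2-en-1-yl)phenol
Conditions: Bu4NF, THF, 0 °C; aq. NH4Cl
Reagents that add atoms: none
Why: Fluoride cleavage of an aryl silyl ether; acetal ethers and the alkene are inert, and the product is the mirror-symmetric phenol on which the regiochemical argument rests.

Step 5
Reactants: 6 3,5-bis(methoxymethoxy)-4-(3-methylbut-2-en-1-yl)phenol
Product: 7 2-bromo-3,5-bis(methoxymethoxy)-4-(3-methylbut-2-en-1-yl)phenol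
Conditions: NBS (1.0 equiv), CH2Cl2, −78 °C
Reagents that add atoms: N-bromosuccinimide, O=C1CCC(=O)N1Br
Why: Electrophilic aromatic bromination of a phloroglucinol-type ring, which should be far more nucleophilic than the trisubstituted alkene at low temperature without a protic nucleophile; the two free ring positions are equivalent, so only one monobromide can form.

Step 6
Reactants: 7 2-bromo-3,5-bis(methoxymethoxy)-4-(3-methylbut-2-en-1-yl)phenol
Product: 10 3,5-bis(methoxymethoxy)-4-(3-methylbut-2-en-1-yl)-2-(trimethylsilyl)phenyl trifluoromethanesulfonate, via trimethylsilyl ether 8 (not isolated), via lithium 2-silylphenoxide 9 (not isolated)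
Conditions: (Me3Si)2NH, THF, 65 °C, then evaporation; n-BuLi, THF, −100 °C; Tf2O, −100 °C to rt
Reagents that add atoms: hexamethyldisilazane, C[Si](C)(C)N[Si](C)(C)C; trifluoromethanesulfonic anhydride, O=S(=O)(OS(=O)(=O)C(F)(F)F)C(F)(F)F
Why: The standard entry to ortho-silylaryl triflates: bromine–lithium exchange on 8 is faster than any deprotonation, the aryllithium undergoes the 1,3 oxygen-to-carbon silyl shift (retro-Brook) to 9, and the phenoxide is triflated.

Step 7
Reactants: 11 geraniol ((2E)-3,7-dimethylocta-2,6-dien-1-ol)
Product: 12 [(2S,3S)-3-methyl-3-(4-methylpent-3-en-1-yl)oxiran-2-yl]methanol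
Conditions: Ti(OiPr)4 (5 mol%), L-(+)-diethyl tartrate (6 mol%), t-BuOOH, 4 Å MS, CH2Cl2, −20 °C
Reagents that add atoms: tert-butyl hydroperoxide, CC(C)(C)OO
Why: Sharpless asymmetric epoxidation; the titanium tartrate complex binds the allylic alcohol, so only the 2,3-alkene reacts, and the L-tartrate delivers oxygen to the face that gives the (2S,3S) epoxide.

Step 8
Reactants: 12 [(2S,3S)-3-methyl-3-(4-methylpent-3-en-1-yl)oxiran-2-yl]methanol
Product: 13 (2S,3R)-3,7-dimethyloct-6-ene-1,2,3-triol
Conditions: HClO4 (cat.), THF/H2O 3:1, 0 °C to rt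
Reagents that add atoms: water, O
Why: Acid-catalysed epoxide hydrolysis: water attacks the protonated epoxide from the rear at the tertiary C3 (better cation stabilisation, and C2 is deactivated by the hydroxymethyl group), inverting C3 to R while C2 stays S; this is the anti relationship of the target diol.

Step 9
Reactants: 13 (2S,3R)-3,7-dimethyloct-6-ene-1,2,3-triol
Product: 14 (2S,3R)-2,3-dihydroxy-3,7-dimethyloct-6-en-1-yl 4-methylbenzenesulfonate
Conditions: TsCl (1.05 equiv), Bu2SnO (2 mol%), Et3N, CH2Cl2, 0 °C
Reagents that add atoms: 4-methylbenzenesulfonyl chloride, Cc1ccc(S(=O)(=O)Cl)cc1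
Why: Tin-acetal-catalysed selective sulfonylation of the primary hydroxyl of a 1,2-diol; the tertiary hydroxyl is inert and no stereocentre is involved.

Step 10
Reactants: 14 (2S,3R)-2,3-dihydroxy-3,7-dimethyloct-6-en-1-yl 4-methylbenzenesulfonate
Product: 16 ethyl (5S)-5-[(2R)-2-hydroxy-6-methylhept-5-en-2-yl]-2-oxooxolane-3-carboxylate (both C3 epimers), via terminal epoxide 15 (not isolated)
Conditions: CH2(CO2Et)2 (3 equiv), NaOEt (3 equiv), EtOH, 0 °C to 70 °C; aq. NH4Cl
Reagents that add atoms: diethyl malonate, CCOC(=O)CC(=O)OCC
Why: The C2 alkoxide closes onto C1 to give epoxide 15, the malonate anion opens it at the unsubstituted carbon (classical malonic ester route to butyrolactones) and the alkoxide lactonises onto one ester; no bond to a stereocentre is broken, and reversible Payne isomerisation of 15 to the inner epoxy alcohol only stores material and drains back through 15.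

Step 11
Reactants: 16 ethyl (5S)-5-[(2R)-2-hydroxy-6-methylhept-5-en-2-yl]-2-oxooxolane-3-carboxylate
Product: 17 (5S)-5-[(2R)-2-hydroxy-6-methylhept-5-en-2-yl]oxolan-2-one
Conditions: LiCl, H2O (2 equiv), DMSO, 140 °C
Reagents that add atoms: none
Why: Krapcho dealkoxycarbonylation of the activated ester under neutral conditions, which avoids hot acid on the tertiary alcohol and the alkene; the epimeric centre of 16 is removed.

Step 12
Reactants: 17 (5S)-5-[(2R)-2-hydroxy-6-methylhept-5-en-2-yl]oxolan-2-one
Product: 18 methyl 3-[(4S,5R)-2,2,5-trimethyl-5-(4-methylpent-3-en-1-yl)-1,3-dioxolan-4-yl]propanoate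
Conditions: Me2C(OMe)2, MeOH, camphorsulfonic acid (cat.), rt
Reagents that add atoms: 2,2-dimethoxypropane, COC(C)(C)OC; methanol, CO
Why: Acid-catalysed methanolysis of the γ-lactone is pulled forward by ketalisation of the released secondary–tertiary 1,2-diol, a known way to open hydroxyalkyl butyrolactones to acetonide esters; only the acyl C–O bond is broken, so both stereocentres are retained.

Step 13
Reactants: 18 methyl 3-[(4S,5R)-2,2,5-trimethyl-5-(4-methylpent-3-en-1-yl)-1,3-dioxolan-4-yl]propanoate
Product: 19 3-[(4S,5R)-2,2,5-trimethyl-5-(4-methylpent-3-en-1-yl)-1,3-dioxolan-4-yl]propanoic acid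
Conditions: LiOH, THF/MeOH/H2O, rt; cold 0.5 M HCl to pH 4
Reagents that add atoms: lithium hydroxide, [Li+].[OH-]
Why: Ester saponification; the ketal is stable to base and to brief cold acidification, and it blocks relactonisation.

Step 14
Reactants: 20 2,4-dihydroxybenzoic acid
Product: 22 2,4-bis(methoxymethoxy)benzoic acid, via methoxymethyl ester 21 (not isolated)
Conditions: NaH (3.5 equiv), MeOCH2Cl (3.5 equiv), DMF, 0 °C to rt; then KOH, MeOH/H2O, 50 °C; cold dilute HCl to pH 4
Reagents that add atoms: chloromethyl methyl ether, COCCl; potassium hydroxide, [K+].[OH-]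
Why: Exhaustive alkylation of both phenoxides and the carboxylate (NaH is needed for the hydrogen-bonded 2-hydroxyl), then hydroxide cleaves only the acyloxymethyl ester while the aryl acetal ethers are base-stable.

Step 15
Reactants: 10 3,5-bis(methoxymethoxy)-4-(3-methylbut-2-en-1-yl)-2-(trimethylsilyl)phenyl trifluoromethanesulfonate; 19 3-[(4S,5R)-2,2,5-trimethyl-5-(4-methylpent-3-en-1-yl)-1,3-dioxolan-4-yl]propanoic acid
Product: 24 1-[6-hydroxy-2,4-bis(methoxymethoxy)-3-(3-methylbut-2-en-1-yl)phenyl]-3-[(4S,5R)-2,2,5-trimethyl-5-(4-methylpent-3-en-1-yl)-1,3-dioxolan-4-yl]propan-1-one, via aryne 23 (not isolated)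
Conditions: 10 (1.5 equiv), CsF (4 equiv), THF, 125 °C, sealed tube; aq. NH4Cl
Reagents that add atoms: none
Why: Fluoride removes the trimethylsilyl group of 10 and triflate departs, giving aryne 23 (the future C8a≡C4a) in the presence of the caesium carboxylate of 19. The carboxylate oxygen adds to the aryne carbon remote from the flanking methoxymethoxy group (future C8a), because the inductively withdrawing C5 oxygen distorts the triple bond so that the developing aryl anion sits on the carbon next to it (future C4a). That anion attacks the carbonyl of the aryl ester just formed through a four-membered alkoxide, which collapses to the phenoxide ketone, so the aryne is inserted into the acid C–O bond and O–C8a and C4–C4a are formed. The closest known reaction type is the fluoride-induced formal insertion of arynes into the C–O bond of carboxylic acids in hot THF, which gives ortho-hydroxyaryl ketones, applied here to a 3-alkoxyaryne. No ring is closed and no stereocentre is formed; the chain stereocentres lie γ and δ to the reacting carbonyl, carry no acidic hydrogen and are locked in the ketal, so they are not touched. The selectivity needed is regiochemical (oxygen on C8a, acyl on C4a) and it is secured twice: by the ether beside the triple bond, and by the mirror symmetry of phenol 6, which allows only one aryne, so the prenyl group can only end at C6 and the free hydroxyl can only be O1. Aprotic THF at high temperature is chosen so that intramolecular acyl transfer outruns protonation of the aryl anion.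

Step 16
Reactants: 24 1-[6-hydroxy-2,4-bis(methoxymethoxy)-3-(3-methylbut-2-en-1-yl)phenyl]-3-[(4S,5R)-2,2,5-trimethyl-5-(4-methylpent-3-en-1-yl)-1,3-dioxolan-4-yl]propan-1-one; 22 2,4-bis(methoxymethoxy)benzoic acid
Product: 25 3,5-bis(methoxymethoxy)-4-(3-methylbut-2-en-1-yl)-2-{3-[(4S,5R)-2,2,5-trimethyl-5-(4-methylpent-3-en-1-yl)-1,3-dioxolan-4-yl]propanoyl}phenyl 2,4-bis(methoxymethoxy)benzoate
Conditions: EDC·HCl, DMAP, CH2Cl2, rt
Reagents that add atoms: none
Why: Carbodiimide/DMAP (Steglich-type) esterification of the single free hydroxyl of 24; no acid chloride and no hydrogen chloride are involved, so the acetal ethers and the ketal are safe.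

Step 17
Reactants: 25 3,5-bis(methoxymethoxy)-4-(3-methylbut-2-en-1-yl)-2-{3-[(4S,5R)-2,2,5-trimethyl-5-(4-methylpent-3-en-1-yl)-1,3-dioxolan-4-yl]propanoyl}phenyl 2,4-bis(methoxymethoxy)benzoate
Product: 26 1-[2,4-bis(methoxymethoxy)phenyl]-3-[6-hydroxy-2,4-bis(methoxymethoxy)-3-(3-methylbut-2-en-1-yl)phenyl]-2-{[(4S,5R)-2,2,5-trimethyl-5-(4-methylpent-3-en-1-yl)-1,3-dioxolan-4-yl]methyl}propane-1,3-dione (epimers at C2, in equilibrium with the cyclic hemiketal)
Conditions: LiN(SiMe3)2 (3 equiv), THF, −78 °C to 0 °C; AcOH quench
Reagents that add atoms: none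
Why: Baker–Venkataraman rearrangement: the ketone enolate attacks the neighbouring aryl ester through a six-membered transition state and forms the C2–C3 bond; the new stereocentre between the carbonyls is uncontrolled and is destroyed in step 18.

Step 18
Reactants: 26 1-[2,4-bis(methoxymethoxy)phenyl]-3-[6-hydroxy-2,4-bis(methoxymethoxy)-3-(3-methylbut-2-en-1-yl)phenyl]-2-{[(4S,5R)-2,2,5-trimethyl-5-(4-methylpent-3-en-1-yl)-1,3-dioxolan-4-yl]methyl}propane-1,3-dione
Product: 27 2-[2,4-bis(methoxymethoxy)phenyl]-5,7-bis(methoxymethoxy)-6-(3-methylbut-2-en-1-yl)-3-{[(4S,5R)-2,2,5-trimethyl-5-(4-methylpent-3-en-1-yl)-1,3-dioxolan-4-yl]methyl}-4H-chromen-4-one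
Conditions: p-TsOH (10 mol%), 4 Å MS, CH2Cl2, rt
Reagents that add atoms: none
Why: Cyclodehydration of an ortho-hydroxyaryl 1,3-diketone: the free C8a hydroxyl adds to the ring B ketone, and the hemiketal ionises easily (oxocarbenium stabilised by the dioxygenated ring B) and loses the C3 proton; only the C8a oxygen is free, so closure can only give the 6-prenyl flavone, and the sieves take up the water so that the acetal ethers and the ketal should persist.

Step 19
Reactants: 27 2-[2,4-bis(methoxymethoxy)phenyl]-5,7-bis(methoxymethoxy)-6-(3-methylbut-2-en-1-yl)-3-{[(4S,5R)-2,2,5-trimethyl-5-(4-methylpent-3-en-1-yl)-1,3-dioxolan-4-yl]methyl}-4H-chromen-4-one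
Product: 28 2-(2,4-dihydroxyphenyl)-3-[(2S,3R)-2,3-dihydroxy-3,7-dimethyloct-6-en-1-yl]-5,7-dihydroxy-6-(3-methylbut-2-en-1-yl)-4H-chromen-4-one (CNP0113932.1)
Conditions: 2 M aq. HCl/MeOH 1:4, 40 °C
Reagents that add atoms: none
Why: Acid-catalysed acetal exchange removes the four methoxymethyl ethers and the isopropylidene ketal in one operation; dilute acid in methanol at moderate temperature should be too weak to protonate the trisubstituted alkenes, and neither carbinol C–O bond is broken, so the (2S,3R) configuration is retained.

## Compound list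

1 | phloroglucinol (benzene-1,3,5-triol) | Oc1cc(O)cc(O)c1 | starting material
2 | 3,5-bis(methoxymethoxy)phenol | COCOc1cc(O)cc(OCOC)c1 | intermediate
3 | [3,5-bis(methoxymethoxy)phenoxy]tri(propan-2-yl)silane | COCOc1cc(O[Si](C(C)C)(C(C)C)C(C)C)cc(OCOC)c1 | intermediate
4 | 1-bromo-3-methylbut-2-ene | CC(C)=CCBr | starting material
5 | [3,5-bis(methoxymethoxy)-4-(3-methylbut-2-en-1-yl)phenoxy]tri(propan-2-yl)silane | COCOc1cc(O[Si](C(C)C)(C(C)C)C(C)C)cc(OCOC)c1CC=C(C)C | intermediate
6 | 3,5-bis(methoxymethoxy)-4-(3-methylbut-2-en-1-yl)phenol | COCOc1cc(O)cc(OCOC)c1CC=C(C)C | intermediate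
7 | 2-bromo-3,5-bis(methoxymethoxy)-4-(3-methylbut-2-en-1-yl)phenol | COCOc1cc(O)c(Br)c(OCOC)c1CC=C(C)C | intermediate
8 | [2-bromo-3,5-bis(methoxymethoxy)-4-(3-methylbut-2-en-1-yl)phenoxy]trimethylsilane | COCOc1cc(O[Si](C)(C)C)c(Br)c(OCOC)c1CC=C(C)C | intermediate (not isolated)
9 | lithium 3,5-bis(methoxymethoxy)-4-(3-methylbut-2-en-1-yl)-2-(trimethylsilyl)phenoxide | [Li+].[O-]c1cc(OCOC)c(CC=C(C)C)c(OCOC)c1[Si](C)(C)C | intermediate (not isolated)
10 | 3,5-bis(methoxymethoxy)-4-(3-methylbut-2-en-1-yl)-2-(trimethylsilyl)phenyl trifluoromethanesulfonate | C[Si](C)(C)c1c(OS(=O)(=O)C(F)(F)F)cc(OCOC)c(CC=C(C)C)c1OCOC | intermediate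
11 | geraniol ((2E)-3,7-dimethylocta-2,6-dien-1-ol) | CC(C)=CCC/C(C)=C/CO | starting material
12 | [(2S,3S)-3-methyl-3-(4-methylpent-3-en-1-yl)oxiran-2-yl]methanol | CC(C)=CCC[C@]1(C)O[C@H]1CO | intermediate
13 | (2S,3R)-3,7-dimethyloct-6-ene-1,2,3-triol | CC(C)=CCC[C@@](C)(O)[C@@H](O)CO | intermediate
14 | (2S,3R)-2,3-dihydroxy-3,7-dimethyloct-6-en-1-yl 4-methylbenzenesulfonate | CC(C)=CCC[C@@](C)(O)[C@@H](O)COS(=O)(=O)c1ccc(C)cc1 | intermediate
15 | (2R)-6-methyl-2-[(2S)-oxiran-2-yl]hept-5-en-2-ol | CC(C)=CCC[C@@](C)(O)[C@@H]1CO1 | intermediate (not isolated)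
16 | ethyl (5S)-5-[(2R)-2-hydroxy-6-methylhept-5-en-2-yl]-2-oxooxolane-3-carboxylate | CC(C)=CCC[C@@](C)(O)[C@@H]1CC(C(=O)OCC)C(=O)O1 | intermediate
17 | (5S)-5-[(2R)-2-hydroxy-6-methylhept-5-en-2-yl]oxolan-2-one | CC(C)=CCC[C@@](C)(O)[C@@H]1CCC(=O)O1 | intermediate
18 | methyl 3-[(4S,5R)-2,2,5-trimethyl-5-(4-methylpent-3-en-1-yl)-1,3-dioxolan-4-yl]propanoate | CC(C)=CCC[C@@](C)(OC1(C)C)[C@@H](O1)CCC(=O)OC | intermediate
19 | 3-[(4S,5R)-2,2,5-trimethyl-5-(4-methylpent-3-en-1-yl)-1,3-dioxolan-4-yl]propanoic acid | CC(C)=CCC[C@@](C)(OC1(C)C)[C@@H](O1)CCC(=O)O | intermediate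
20 | 2,4-dihydroxybenzoic acid | O=C(O)c1ccc(O)cc1O | starting material
21 | methoxymethyl 2,4-bis(methoxymethoxy)benzoate | COCOC(=O)c1ccc(OCOC)cc1OCOC | intermediate (not isolated)
22 | 2,4-bis(methoxymethoxy)benzoic acid | COCOc1ccc(C(=O)O)c(OCOC)c1 | intermediate
23 | 3,5-bis(methoxymethoxy)-4-(3-methylbut-2-en-1-yl)benzyne | COCOC1=C(CC=C(C)C)C(OCOC)=CC#C1 | intermediate (not isolated)
24 | 1-[6-hydroxy-2,4-bis(methoxymethoxy)-3-(3-methylbut-2-en-1-yl)phenyl]-3-[(4S,5R)-2,2,5-trimethyl-5-(4-methylpent-3-en-1-yl)-1,3-dioxolan-4-yl]propan-1-one | CC(C)=CCC[C@@](C)(OC1(C)C)[C@@H](O1)CCC(=O)c1c(O)cc(OCOC)c(CC=C(C)C)c1OCOC | intermediate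
25 | 3,5-bis(methoxymethoxy)-4-(3-methylbut-2-en-1-yl)-2-{3-[(4S,5R)-2,2,5-trimethyl-5-(4-methylpent-3-en-1-yl)-1,3-dioxolan-4-yl]propanoyl}phenyl 2,4-bis(methoxymethoxy)benzoate | CC(C)=CCC[C@@](C)(OC1(C)C)[C@@H](O1)CCC(=O)c1c(OC(=O)c2ccc(OCOC)cc2OCOC)cc(OCOC)c(CC=C(C)C)c1OCOC | intermediate
26 | 1-[2,4-bis(methoxymethoxy)phenyl]-3-[6-hydroxy-2,4-bis(methoxymethoxy)-3-(3-methylbut-2-en-1-yl)phenyl]-2-{[(4S,5R)-2,2,5-trimethyl-5-(4-methylpent-3-en-1-yl)-1,3-dioxolan-4-yl]methyl}propane-1,3-dione | CC(C)=CCC[C@@](C)(OC1(C)C)[C@@H](O1)CC(C(=O)c1ccc(OCOC)cc1OCOC)C(=O)c1c(O)cc(OCOC)c(CC=C(C)C)c1OCOC | intermediate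
27 | 2-[2,4-bis(methoxymethoxy)phenyl]-5,7-bis(methoxymethoxy)-6-(3-methylbut-2-en-1-yl)-3-{[(4S,5R)-2,2,5-trimethyl-5-(4-methylpent-3-en-1-yl)-1,3-dioxolan-4-yl]methyl}-4H-chromen-4-one | CC(C)=CCC[C@@](C)(OC1(C)C)[C@@H](O1)Cc1c(-c2ccc(OCOC)cc2OCOC)oc2cc(OCOC)c(CC=C(C)C)c(OCOC)c2c1=O | intermediate
28 | 2-(2,4-dihydroxyphenyl)-3-[(2S,3R)-2,3-dihydroxy-3,7-dimethyloct-6-en-1-yl]-5,7-dihydroxy-6-(3-methylbut-2-en-1-yl)-4H-chromen-4-one | CC(C)=CCC[C@@](C)(O)[C@@H](O)Cc1c(-c2ccc(O)cc2O)oc2cc(O)c(CC=C(C)C)c(O)c2c1=O | target

## Step count and least certain steps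

Total: 19 steps. Longest linear sequence: 12 steps (11 to 28 through steps 7–13 and 15–19). The aryne branch has 6 steps before the union and the ring B acid 1 step.

**Step 15 (key step).** The aryl anion formed after carboxylate addition may be protonated by the acid before it attacks the ester carbonyl, which gives an aryl ester with no C–C bond. The aryne may also undergo ene reactions with the two prenyl-type alkenes, and the product phenoxide may be arylated by a second aryne. Fallback: the same acyl shift is run from an aryllithium generated without a proton source. Bromophenol 7 and acid 19 are coupled with EDC and DMAP to give 2-bromo-3,5-bis(methoxymethoxy)-4-(3-methylbut-2-en-1-yl)phenyl 3-[(4S,5R)-2,2,5-trimethyl-5-(4-methylpent-3-en-1-yl)-1,3-dioxolan-4-yl]propanoate F1. Treatment of F1 with t-BuLi in THF at −100 °C causes bromine–lithium exchange and the anionic Fries-type oxygen-to-carbon acyl migration, and protonation returns the route at ketone 24.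

**Step 8.** Opening at the tertiary carbon may proceed partly through a cation-like pathway with retention at C3, which gives the diastereomeric triol. A minor attack of water at C2 gives the enantiomer of 13 and lowers the enantiomeric purity. Fallback: the same triol is reached by two strictly bimolecular displacements from the other epoxide enantiomer. Geraniol 11 is epoxidised with Ti(OiPr)4, D-(−)-diethyl tartrate and t-BuOOH to [(2R,3R)-3-methyl-3-(4-methylpent-3-en-1-yl)oxiran-2-yl]methanol F2. Heating F2 in 0.5 M NaOH in t-BuOH/H2O brings about Payne rearrangement (inversion at C2) and hydroxide opening of the terminal epoxide at C1, which returns the route at triol 13.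

**Step 5.** Electrophilic bromine may attack the prenyl alkene in competition with the ring, or a second bromination may follow the first. Fallback: the silyl group is introduced by directed metalation without any electrophilic halogen. Phenol 6 is carbamoylated with Et2NCOCl and K2CO3 in MeCN to 3,5-bis(methoxymethoxy)-4-(3-methylbut-2-en-1-yl)phenyl N,N-diethylcarbamate F3. Lithiation between the carbamate and the acetal ether with s-BuLi and TMEDA at −78 °C and quenching with Me3SiCl gives 3,5-bis(methoxymethoxy)-4-(3-methylbut-2-en-1-yl)-2-(trimethylsilyl)phenyl N,N-diethylcarbamate F4. Reductive cleavage with LiAlH4 gives 3,5-bis(methoxymethoxy)-4-(3-methylbut-2-en-1-yl)-2-(trimethylsilyl)phenol F5, and triflation with Tf2O and pyridine returns the route at triflate 10.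

**Step 18.** The acid may remove the methoxymethyl group on the C5 oxygen before dehydration is complete, after which ring closure through that oxygen would give the 8-prenyl isomer. The water released may also hydrolyse the ketal. Fallback: the hemiketal form of 26 is dehydrated under basic conditions with SOCl2 in pyridine at 0 °C (chlorosulfite formation and base-induced elimination, known for stable 2-hydroxychromanones). This starts from 26, returns at 27 and makes no new compound (F0).

**Step 19.** The protic acid may cyclise the prenyl group onto the C5 or C7 hydroxyl, or the tertiary hydroxyl onto the chain alkene, and the hindered ketal may hydrolyse so slowly that forcing conditions are needed. Fallback: the deprotection is staged and the phenols are freed without protic acid. Flavone 27 is treated with Me3SiOTf and 2,2'-bipyridyl in CH2Cl2 at 0 °C and then with water, which converts the aryl acetal ethers into phenols and gives 2-(2,4-dihydroxyphenyl)-5,7-dihydroxy-6-(3-methylbut-2-en-1-yl)-3-{[(4S,5R)-2,2,5-trimethyl-5-(4-methylpent-3-en-1-yl)-1,3-dioxolan-4-yl]methyl}-4H-chromen-4-one F6. The ketal of F6 is then removed with 80% aqueous acetic acid at 40 °C, which returns the route at target 28.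

## Further compounds

F1 | step 15 | 2-bromo-3,5-bis(methoxymethoxy)-4-(3-methylbut-2-en-1-yl)phenyl 3-[(4S,5R)-2,2,5-trimethyl-5-(4-methylpent-3-en-1-yl)-1,3-dioxolan-4-yl]propanoate | CC(C)=CCC[C@@](C)(OC1(C)C)[C@@H](O1)CCC(=O)Oc1cc(OCOC)c(CC=C(C)C)c(OCOC)c1Br
F2 | step 8 | [(2R,3R)-3-methyl-3-(4-methylpent-3-en-1-yl)oxiran-2-yl]methanol | CC(C)=CCC[C@@]1(C)O[C@@H]1CO
F3 | step 5 | 3,5-bis(methoxymethoxy)-4-(3-methylbut-2-en-1-yl)phenyl N,N-diethylcarbamate | CCN(CC)C(=O)Oc1cc(OCOC)c(CC=C(C)C)c(OCOC)c1
F4 | step 5 | 3,5-bis(methoxymethoxy)-4-(3-methylbut-2-en-1-yl)-2-(trimethylsilyl)phenyl N,N-diethylcarbamate | CCN(CC)C(=O)Oc1cc(OCOC)c(CC=C(C)C)c(OCOC)c1[Si](C)(C)C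
F5 | step 5 | 3,5-bis(methoxymethoxy)-4-(3-methylbut-2-en-1-yl)-2-(trimethylsilyl)phenol | Oc1cc(OCOC)c(CC=C(C)C)c(OCOC)c1[Si](C)(C)C
F0 | step 18 | none | none
F6 | step 19 | 2-(2,4-dihydroxyphenyl)-5,7-dihydroxy-6-(3-methylbut-2-en-1-yl)-3-{[(4S,5R)-2,2,5-trimethyl-5-(4-methylpent-3-en-1-yl)-1,3-dioxolan-4-yl]methyl}-4H-chromen-4-one | CC(C)=CCC[C@@](C)(OC1(C)C)[C@@H](O1)Cc1c(-c2ccc(O)cc2O)oc2cc(O)c(CC=C(C)C)c(O)c2c1=O
A1 | alternative 1 | 2-[2,4-bis(methoxymethoxy)phenyl]-5,7-dihydroxy-6-(3-methylbut-2-en-1-yl)-3-{[(4S,5R)-2,2,5-trimethyl-5-(4-methylpent-3-en-1-yl)-1,3-dioxolan-4-yl]methyl}-4H-chromen-4-one | CC(C)=CCC[C@@](C)(OC1(C)C)[C@@H](O1)Cc1c(-c2ccc(OCOC)cc2OCOC)oc2cc(O)c(CC=C(C)C)c(O)c2c1=O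
A2 | alternative 1 | methyl 4-{6-[2,4-bis(methoxymethoxy)phenyl]-4-oxo-5-{[(4S,5R)-2,2,5-trimethyl-5-(4-methylpent-3-en-1-yl)-1,3-dioxolan-4-yl]methyl}-4H-pyran-2-yl}-2-(3-methylbut-2-en-1-yl)-3-oxobutanoate | CC(C)=CCC[C@@](C)(OC1(C)C)[C@@H](O1)Cc1c(-c2ccc(OCOC)cc2OCOC)oc(CC(=O)C(CC=C(C)C)C(=O)OC)cc1=O
A3 | alternative 2 | 2-(2,4-dihydroxyphenyl)-5,7-bis(methoxymethoxy)-6-(3-methylbut-2-en-1-yl)-3-{[(4S,5R)-2,2,5-trimethyl-5-(4-methylpent-3-en-1-yl)-1,3-dioxolan-4-yl]methyl}-4H-chromen-4-one | CC(C)=CCC[C@@](C)(OC1(C)C)[C@@H](O1)Cc1c(-c2ccc(O)cc2O)oc2cc(OCOC)c(CC=C(C)C)c(OCOC)c2c1=O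
A4 | alternative 2 | 2-ethynyl-5,7-bis(methoxymethoxy)-6-(3-methylbut-2-en-1-yl)-3-{[(4S,5R)-2,2,5-trimethyl-5-(4-methylpent-3-en-1-yl)-1,3-dioxolan-4-yl]methyl}-4H-chromen-4-one | CC(C)=CCC[C@@](C)(OC1(C)C)[C@@H](O1)Cc1c(C#C)oc2cc(OCOC)c(CC=C(C)C)c(OCOC)c2c1=O
A5 | alternative 2 | 1-methoxy-1,3-bis(trimethylsilyloxy)buta-1,3-diene | COC(O[Si](C)(C)C)=CC(=C)O[Si](C)(C)C
A6 | alternative 3 | 2-[2,4-bis(methoxymethoxy)phenyl]-5,7-bis(methoxymethoxy)-6-(3-methylbut-2-en-1-yl)-3-{[(4S,5R)-2,2,5-trimethyl-5-(4-methylpent-3-en-1-yl)-1,3-dioxolan-4-yl]methyl}-4H-chromen-4-one | CC(C)=CCC[C@@](C)(OC1(C)C)[C@@H](O1)Cc1c(-c2ccc(OCOC)cc2OCOC)oc2cc(OCOC)c(CC=C(C)C)c(OCOC)c2c1=O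
A7 | alternative 3 | 6-hydroxy-2,4-bis(methoxymethoxy)-3-(3-methylbut-2-en-1-yl)benzaldehyde | O=Cc1c(O)cc(OCOC)c(CC=C(C)C)c1OCOC
A8 | alternative 3 | (4S,5R)-4-{3-[2,4-bis(methoxymethoxy)phenyl]prop-2-yn-1-yl}-2,2,5-trimethyl-5-(4-methylpent-3-en-1-yl)-1,3-dioxolane | CC(C)=CCC[C@@](C)(OC1(C)C)[C@@H](O1)CC#Cc1ccc(OCOC)cc1OCOC
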